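## Structural features

The target is the 3‑hydrogen sulfate of (2R,3R,2'R,3'R)‑β,β‑carotene‑2,3,2',3'‑tetrol. Two trimethylcyclohexene end rings (carotenoid numbering: quaternary C1, tetrasubstituted C5=C6) are joined through C6 and C6' by an all‑E nonaene chain, C7 to C7', with methyl branches at C9, C13, C13' and C9'. Each ring carries two adjacent stereocentres, C2 and C3, with trans oxygens. C2 is neopentyl, wedged between quaternary C1 and C3. Both pairs are (R,R) and are separated by the achiral chain. The two ends differ only at O3, a sulfate monoester on one ring and a free hydroxyl on the other, so one of four secondary hydroxyls must be singled out. The fragile parts are the polyene (light, oxygen, acid, E/Z drift at the hindered C7=C8 bonds), the sulfate monoester (acid solvolysis, displacement by a vicinal alkoxide) and any mono‑protected vicinal diol (silyl migration). The chain is not the real difficulty, since the C20 dialdehyde core is available. The difficulty is to create the trans‑2,3‑dioxygenation enantioselectively on a ring with no other handle, and to keep O2 and O3 distinguishable until sulfation. The key step uses the fact that ring carbons C1 to C6 with their three methyl groups are those of C‑methylated 2,6‑dimethylphenol. In the resulting dienone, C2=C3 is a cis‑disubstituted, conjugated alkene next to quaternary C1, and its cis oxide, opened at allylic C3 with inversion, gives the trans pattern with two different oxygen substituents.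

## Logic of the disconnections

20 ⇒ 19. The three O–Si bonds at O2, O2' and O3' are cut last, so the final operation only frees hydroxyls. The forward step needs a fluoride source that leaves the sulfate ester and the polyene alone and does not build up the O2 alkoxide next to the sulfate.

19 ⇒ 18. The O3–S bond is cut, which makes the sulfate the last heteroatom introduced. The gain is that site selection becomes a matter of protection and not of relative rates. The demand is that 18 has exactly one free hydroxyl, at C3.

18 ⇒ 16 + 12 (through 17). The C7=C8 bond of the ring that will carry the sulfate is cut. A C10 end group with free O3 is split from a C30 aldehyde. The olefination must tolerate a free hydroxyl without strong base and must end E at a hindered position.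

16 ⇒ 13 + 14 (through 15). The C7'=C8' bond of the other end is cut, leaving the symmetrical C20 dialdehyde. The demand is mono‑condensation of a dialdehyde with two equivalent ends.

13 ⇒ 12. The O3–Si bond is cut so that both end groups come from one intermediate, at the cost of one extra step. The demand is silylation in the presence of a phosphonium salt.

12 ⇒ 11. The C7–P bond is cut, giving an allylic alcohol. The forward step must ionise only the allylic primary hydroxyl and spare the secondary O3–H and the silyl ether.

11 ⇒ 10. The two C7–H bonds and the O3–H are traced back to a methyl ester and a pivalate, so that one reduction sets the oxidation level of C7 and unmasks O3.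

10 ⇒ 9. The C6–C7 bond is cut, with a one‑carbon unit added by carbonylation. The demand is oxidative addition at a tetrasubstituted, doubly flanked enol triflate.

9 ⇒ 7 (through 8). The enol O–S bond and the C4–H bond are cut. One operation saturates C4 and fixes the C5=C6 alkene regiospecifically, because C1 has no hydrogen. The demand is 1,4‑ over 1,2‑hydride delivery.

7 ⇒ 6. The O2–Si bond is cut. Silylation follows the opening so that O2 (silyl) and O3 (acyl) are differentiated as a direct result of the oxirane chemistry.

6 ⇒ 5. The C3–O(acyl) bond is cut with inversion. The trans diol derivative becomes a cis oxide, so both stereocentres reduce to one enantioselective event. The demand is anti attack at allylic C3 and not at neopentyl C2.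

5 ⇒ 4. The C2–O and C3–O bonds of the oxirane are cut (key step). All stereochemistry is removed and a flat dienone remains. The demand is enantioface and site selection for the distal cis alkene.

4 ⇒ 1 + 2 (through 3). The C1–CH3 bond is cut, which leads back to a phenol and a methyl donor. The demand is C‑ over O‑alkylation of the phenolate at an already substituted ortho carbon.

## Other disconnections considered

Alternative 1: The cut is at C14–C15 and C14'–C15', removing the central two‑carbon unit. In the forward step ethyne‑1,2‑diylbis(magnesium bromide) A3 adds to two molecules of the bis‑silylated retro‑C19 trienal A2 and gives the C40 acetylenic 14,14'‑diol tetrakis‑TBS ether A1. Acid‑induced dehydration with allylic transposition, semi‑hydrogenation over Pd/CaCO3 poisoned with Pb(OAc)2, and thermal Z→E isomerisation would follow.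
- In its favour: the union is a plain carbonyl addition with no statistical element and no hindered olefination at C7=C8. On chain assembly it is the equal of the chosen plan, and in robustness of the C–C bond formation it is the better one. The epimers at C14 and C14' do not matter because both centres are destroyed.
- Against it here: it says nothing about the ring. A2 still needs an enantiopure ring with the trans diol plus a nine‑carbon side chain, a longer elaboration than the one‑carbon carbonylation that leads to 12. The product is symmetrical and fully silylated, so the single sulfate could only be introduced statistically. The dehydration needs strong acid in the presence of four silyl ethers.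
- Comparison: mechanistically it is polar addition followed by ionisation and partial hydrogenation, against catalytic oxygen transfer followed by stereospecific substitution. About four operations follow the union before sulfation, so the total would exceed the thirteen steps planned here.

Alternative 2: The cut is at ring bond C3–C4. In the forward step SmI2 (divalent samarium) reduces the aldehyde of (2R)‑2‑(tert‑butyldimethylsilyloxy)‑3,3,5‑trimethyl‑4‑oxohex‑5‑enal A5 to a ketyl that adds in a 6‑endo sense to the methylene terminus of the isopropenyl ketone. The product is (3R,4R)‑3‑(tert‑butyldimethylsilyloxy)‑4‑hydroxy‑2,2,6‑trimethylcyclohexanone A4.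
- In its favour: C2 and the gem‑dimethyl carbon come from (R)‑pantolactone A6, so the absolute configuration does not depend on a catalyst. On optical purity this is the better plan. A4 has O2 silylated and O3 free, the same differentiation as in 11, so on that point it is equal, and it could join the present route at the enol triflate stage.
- Against it here: C3 is set by diastereoselection in a radical addition, anti to the neighbouring silyloxy group, which is less secure than the stereospecific inversion used in step 3. The α‑silyloxy aldehyde can epimerise. The reductant is stoichiometric. Reaching A5 from A6 would take about six or seven steps, against five from 1 to 9.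
- Comparison: both plans create the C3 oxygen stereocentre in relation to C2. The chosen plan does so from a single catalytic event and is shorter. Alternative 2 is the safer one on enantiopurity.

Alternative 3: The cut is at C1–C6. In the forward step SnCl4 opens the oxirane of the threo (E)‑5‑(tert‑butyldimethylsilyloxy)‑6,7‑epoxy‑3,7‑dimethyloct‑2‑enyl phenyl sulfone A8 at its tertiary carbon while the trisubstituted alkene attacks, and proton loss gives (2R,3R)‑2‑hydroxy‑3‑(tert‑butyldimethylsilyloxy)‑β‑cyclogeranyl phenyl sulfone A7.
- In its favour: the ring and C7, as a sulfonylmethyl group ready for Julia olefination with 14, arrive together. After ring formation it is therefore the better plan in step economy, since the chosen route spends three steps (6 to 8) on C7 and phosphorus. No stereocentre is created at closure, so on stereochemical risk in the ring‑forming step it is equal or better.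
- Against it here: both stereocentres must be built beforehand in the open chain, which needs two controlling operations (an enantioselective route to the allylic alcohol and a threo‑selective epoxidation). The attacking alkene is deactivated by the allylic sulfone. Hydride shift to a ketone, halohydrin formation and mixtures of alkene isomers compete. A7 has O2 free and O3 silylated, the opposite of what a C3 sulfate needs, so a protecting‑group exchange would be added. The Julia sequence also needs reductive or eliminative removal of sulfur from a polyene.
- Comparison: cationic ring construction with stereochemistry set beforehand, against functionalisation of a ready‑made ring with stereochemistry set catalytically. The overall step count would be similar or higher.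

Key step: step 2

Remark on the sulfate: it is written un‑ionised in 19 and 20; both would be handled as salts (pyridinium, tetrabutylammonium, sodium), and 20 as drawn is the conjugate acid of the stored sodium salt.

Remark on the catalyst: the (S,S) complex is chosen by analogy with the sense of induction on 2,2‑dimethylchromenes, taking the (S,S) complex to give the (3S,4S) chromene oxide, which corresponds spatially to 5. If the sense is opposite on this untried dienone, the (R,R) complex is used and nothing else changes.

Ring positions in the text follow carotenoid numbering; compound names use ring numbering.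

## Route

Step 1
Reactants: 1 2,6-dimethylphenol; 2 iodomethane
Product: 4 2,6,6-trimethylcyclohexa-2,4-dien-1-one, via lithium 2,6-dimethylphenolate 3 (not isolated)
Conditions: n-butyllithium (1.0 equiv), toluene, 0 °C → rt; MeI (4 equiv), sealed vessel, 110 °C, dark; cold KOH/aq MeOH wash; short-path distillation; store at −20 °C in the dark
Reagents that add atoms: n-butyllithium, [Li]CCCC (supplies only the lithium of intermediate 3)
Why: Alkylative dearomatisation by ortho C-alkylation of a tightly aggregated lithium phenolate in a non-polar medium; the methyl-bearing ortho carbon becomes quaternary C1, O-methylation to the anisole is the competing path, and no stereocentre is formed.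

Step 2
Reactants: 4 2,6,6-trimethylcyclohexa-2,4-dien-1-one
Product: 5 (4S,5R)-4,5-epoxy-2,6,6-trimethylcyclohex-2-en-1-one
Conditions: (S,S)-[N,N'-bis(3,5-di-tert-butylsalicylidene)-1,2-cyclohexanediamine]MnCl (trivalent manganese, 5 mol %), 4-phenylpyridine N-oxide (20 mol %), aq NaOCl buffered with Na2HPO4 (pH 11.3), CH2Cl2, 0 °C, dark
Reagents that add atoms: sodium hypochlorite, [Na+].[O-]Cl
Why: Hypochlorite oxidises the trivalent manganese complex to the oxo species of pentavalent manganese, which transfers its oxygen to the alkene that becomes C2–C3, the first C–O bond forming at C2 and leaving a radical at C3 that is allylic to the enone. The closest known reaction type is the Jacobsen–Katsuki epoxidation of cis-disubstituted conjugated olefins such as 2,2-dimethylchromenes and cyclic 1,3-dienes. The oxirane is closed by oxygen-atom transfer, formally a [2+1] addition, the second C–O bond arising by collapse of the C3 radical onto the manganese-bound oxygen; the six-membered ring forbids rotation and forces cis fusion. Both new stereocentres, C2 (R) and C3 (S), are set together by the twofold-symmetric diaminocyclohexane backbone and the tert-butyl groups of the salen ligand, which allow side-on approach of the alkene over the diimine bridge from one enantioface only. Site selection is needed: the γ,δ-alkene is cis-disubstituted and the more electron-rich one, the privileged class for this electrophilic oxidant, whereas the α,β-alkene is trisubstituted and electron-poor. Quaternary C1 on one side and the conjugating vinyl ketone on the other differentiate the two ends of the alkene as the gem-dimethyl carbon and the arene do in a chromene, which is the basis for expecting useful enantioface selection. The N-oxide as axial ligand speeds the catalytic path so that background oxidation by free hypochlorite and dimerisation of 4 are outrun. The oxirane is temporary: its C3–O bond is replaced with inversion in step 3.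

Step 3
Reactants: 5 (4S,5R)-4,5-epoxy-2,6,6-trimethylcyclohex-2-en-1-one
Product: 6 (4R,5R)-5-hydroxy-2,6,6-trimethyl-4-(pivaloyloxy)cyclohex-2-en-1-one
Conditions: pivalic acid (3 equiv), CsO2CC(CH3)3 (cesium pivalate, 0.3 equiv), DMF, 60 °C
Reagents that add atoms: pivalic acid, CC(C)(C)C(=O)O
Why: Base-catalysed acid–epoxide addition, an SN2 opening of a vinyl oxirane by carboxylate: attack goes anti at allylic C3 and not at neopentyl C2, inverting C3 to R and leaving C2 (R) untouched, which gives the trans-2,3 pattern with O3 acylated and O2 free. Stray attack at C2 would give a constitutional isomer, removable by chromatography, so it cannot lower the enantiomeric purity of 6.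

Step 4
Reactants: 6 (4R,5R)-5-hydroxy-2,6,6-trimethyl-4-(pivaloyloxy)cyclohex-2-en-1-one
Product: 7 (4R,5R)-5-(tert-butyldimethylsilyloxy)-2,6,6-trimethyl-4-(pivaloyloxy)cyclohex-2-en-1-one
Conditions: TBSOTf (1.3 equiv), 2,6-lutidine (2 equiv), CH2Cl2, −78 → 0 °C
Reagents that add atoms: tert-butyldimethylsilyl trifluoromethanesulfonate, CC(C)(C)[Si](C)(C)OS(=O)(=O)C(F)(F)F
Why: Silyl triflate silylation of a hindered secondary alcohol; the weak, hindered base at low temperature should not dienolise the γ-acyloxy enone, and no stereocentre is touched.

Step 5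
Reactants: 7 (4R,5R)-5-(tert-butyldimethylsilyloxy)-2,6,6-trimethyl-4-(pivaloyloxy)cyclohex-2-en-1-one
Product: 9 (4R,5R)-5-(tert-butyldimethylsilyloxy)-2,6,6-trimethyl-4-(pivaloyloxy)cyclohex-1-en-1-yl trifluoromethanesulfonate, via lithium enolate 8 (not isolated)
Conditions: LiBH(s-Bu)3 (1.1 equiv), THF, −78 °C; PhNTf2 (1.3 equiv), −78 → 0 °C
Reagents that add atoms: lithium tri-sec-butylborohydride, [Li+].CCC(C)[BH-](C(C)CC)C(C)CC (lithium of intermediate 8); N-phenylbis(trifluoromethanesulfonimide), O=S(=O)(N(c1ccccc1)S(=O)(=O)C(F)(F)F)C(F)(F)F
Why: 1,4-Hydride addition of a bulky borohydride to an α-methylcyclohexenone whose carbonyl is shielded by the gem-dimethyl carbon, then O-sulfonylation of the enolate, as in the conversion of carvone to the enol triflate of dihydrocarvone. The enolate can only be C5=C6 because C1 is quaternary, and the ester, the silyl ether and both stereocentres are spectators at −78 °C.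

Step 6
Reactants: 9 (4R,5R)-5-(tert-butyldimethylsilyloxy)-2,6,6-trimethyl-4-(pivaloyloxy)cyclohex-1-en-1-yl trifluoromethanesulfonate
Product: 10 methyl (4R,5R)-5-(tert-butyldimethylsilyloxy)-2,6,6-trimethyl-4-(pivaloyloxy)cyclohex-1-ene-1-carboxylate
Conditions: Pd(OAc)2 (5 mol %), Ph2P(CH2)3PPh2 (6 mol %), CO (1 atm), MeOH, Et3N, DMF, 70 °C
Reagents that add atoms: carbon monoxide, [C-]#[O+]; methanol, CO
Why: Palladium-catalysed alkoxycarbonylation of an enol triflate (oxidative addition to zerovalent palladium, CO insertion, methanolysis) installs C7; 2,6,6-trimethylcyclohexenyl triflates are an established substrate class for this coupling.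

Step 7
Reactants: 10 methyl (4R,5R)-5-(tert-butyldimethylsilyloxy)-2,6,6-trimethyl-4-(pivaloyloxy)cyclohex-1-ene-1-carboxylate
Product: 11 [(4R,5R)-5-(tert-butyldimethylsilyloxy)-4-hydroxy-2,6,6-trimethylcyclohex-1-en-1-yl]methanol
Conditions: i-Bu2AlH (5 equiv), CH2Cl2, −78 → −20 °C; aq potassium sodium tartrate
Reagents that add atoms: none
Why: Aluminium hydride reduction of both esters: the conjugated methyl ester gives the allylic alcohol and the pivalate is cleaved to the free C3 hydroxyl. The covalent aluminium alkoxide, low temperature and tartrate work-up are chosen to keep the silyl group from migrating from O2 to O3.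

Step 8
Reactants: 11 [(4R,5R)-5-(tert-butyldimethylsilyloxy)-4-hydroxy-2,6,6-trimethylcyclohex-1-en-1-yl]methanol
Product: 12 {[(4R,5R)-5-(tert-butyldimethylsilyloxy)-4-hydroxy-2,6,6-trimethylcyclohex-1-en-1-yl]methyl}triphenylphosphonium bromide
Conditions: PPh3·HBr (1.1 equiv), CH2Cl2, 0 °C → rt, dark
Reagents that add atoms: triphenylphosphine hydrobromide, [Br-].[PH+](c1ccccc1)(c1ccccc1)c1ccccc1
Why: Direct conversion of an allylic alcohol into its phosphonium salt: the protonated primary allylic hydroxyl ionises and PPh3 captures the allyl cation at the unhindered primary terminus C7, as with β-cyclogeraniol. The secondary homoallylic C3 hydroxyl does not ionise, and the hindered silyl ether should survive the weak acid in a non-hydroxylic solvent.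

Step 9
Reactants: 12 {[(4R,5R)-5-(tert-butyldimethylsilyloxy)-4-hydroxy-2,6,6-trimethylcyclohex-1-en-1-yl]methyl}triphenylphosphonium bromide
Product: 13 {[(4R,5R)-4,5-bis(tert-butyldimethylsilyloxy)-2,6,6-trimethylcyclohex-1-en-1-yl]methyl}triphenylphosphonium bromide
Conditions: TBSCl (1.5 equiv), imidazole (3 equiv), DMF, 40 °C; aq NaBr wash
Reagents that add atoms: tert-butyldimethylsilyl chloride, CC(C)(C)[Si](C)(C)Cl
Why: Imidazole-promoted silylation of the accessible secondary C3 hydroxyl; the phosphonium centre is inert, and only part of 12 is used so that the rest serves in step 11.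

Step 10
Reactants: 13 {[(4R,5R)-4,5-bis(tert-butyldimethylsilyloxy)-2,6,6-trimethylcyclohex-1-en-1-yl]methyl}triphenylphosphonium bromide; 14 crocetindialdehyde (all-E)
Product: 16 (2R,3R)-2,3-bis(tert-butyldimethylsilyloxy)-8'-apo-β-caroten-8'-al (all-E), via phosphorus ylide 15 (not isolated)
Conditions: NaN(SiMe3)2 (1.0 equiv), THF, −78 → 0 °C; cannulate into 14 (3 equiv), CH2Cl2/THF, −40 °C → rt, dark; heptane, 80 °C, Ar (7Z → 7E); excess 14 recovered
Reagents that add atoms: none
Why: Wittig olefination with a semi-stabilised allylic ylide; inverse addition to an excess of the dialdehyde favours mono-condensation, and the first olefination lengthens the conjugation of the remaining formyl group and lowers its reactivity. The crowded 7Z isomer is expected to relax thermally to 7E.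

Step 11
Reactants: 16 (2R,3R)-2,3-bis(tert-butyldimethylsilyloxy)-8'-apo-β-caroten-8'-al (all-E); 12 {[(4R,5R)-5-(tert-butyldimethylsilyloxy)-4-hydroxy-2,6,6-trimethylcyclohex-1-en-1-yl]methyl}triphenylphosphonium bromide
Product: 18 (2R,3R,2'R,3'R)-2,2',3'-tris(tert-butyldimethylsilyloxy)-β,β-caroten-3-ol (all-E), via hydroxy phosphorus ylide 17 (not isolated)
Conditions: 12 (1.5 equiv), 1,2-epoxybutane/EtOH (4:1), 65 °C, dark, Ar; heptane, 80 °C (Z → E)
Reagents that add atoms: none
Why: Wittig olefination under acid-scavenger conditions: bromide opens the oxirane and the resulting alkoxide deprotonates the phosphonium salt, so the ylide forms at low concentration without a stoichiometric strong base. The C3 hydroxyl therefore stays protonated and silyl migration from O2 is avoided; heating equilibrates the new C7=C8 bond to E.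

Step 12
Reactants: 18 (2R,3R,2'R,3'R)-2,2',3'-tris(tert-butyldimethylsilyloxy)-β,β-caroten-3-ol (all-E)
Product: 19 (2R,3R,2'R,3'R)-2,2',3'-tris(tert-butyldimethylsilyloxy)-β,β-caroten-3-yl hydrogen sulfate
Conditions: SO3·pyridine (5 equiv), pyridine/DMF, rt, dark, Ar; aq NaHCO3 (sodium salt)
Reagents that add atoms: sulfur trioxide–pyridine complex, O=S(=O)([O-])[n+]1ccccc1
Why: O-Sulfation of an alcohol with an amine–SO3 complex, the usual way to carotenoid sulfates; 18 has a single free hydroxyl, so the site is fixed by protection, and C3 keeps its configuration because only an O–S bond forms.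

Step 13
Reactants: 19 (2R,3R,2'R,3'R)-2,2',3'-tris(tert-butyldimethylsilyloxy)-β,β-caroten-3-yl hydrogen sulfate
Product: 20 (2R,3R,2'R,3'R)-2,2',3'-trihydroxy-β,β-caroten-3-yl hydrogen sulfate (all-E)
Conditions: Bu4NF (9 equiv), AcOH (9 equiv), THF, rt → 40 °C, dark, Ar; reversed-phase chromatography; Na+ exchange resin for storage
Reagents that add atoms: none
Why: Fluoride-induced cleavage of the three silyl ethers; sulfate monoesters are inert to fluoride. Buffering with acetic acid keeps the O2 alkoxide trans to the sulfate from building up, which would otherwise threaten displacement of sulfate with oxirane closure.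

## Compound list

1 | 2,6-dimethylphenol | Cc1cccc(C)c1O | starting material
2 | iodomethane | CI | starting material
3 | lithium 2,6-dimethylphenolate | [Li+].[O-]c1c(C)cccc1C | intermediate (not isolated)
4 | 2,6,6-trimethylcyclohexa-2,4-dien-1-one | CC1=CC=CC(C)(C)C1=O | intermediate
5 | (4S,5R)-4,5-epoxy-2,6,6-trimethylcyclohex-2-en-1-one (cis oxide; 2R,3S in carotenoid numbering) | O=C1C(C)=C[C@@H]2O[C@@H]2C1(C)C | intermediate
6 | (4R,5R)-5-hydroxy-2,6,6-trimethyl-4-(pivaloyloxy)cyclohex-2-en-1-one | O=C1C(C)=C[C@@H](OC(=O)C(C)(C)C)[C@H](O)C1(C)C | intermediate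
7 | (4R,5R)-5-(tert-butyldimethylsilyloxy)-2,6,6-trimethyl-4-(pivaloyloxy)cyclohex-2-en-1-one | O=C1C(C)=C[C@@H](OC(=O)C(C)(C)C)[C@H](O[Si](C)(C)C(C)(C)C)C1(C)C | intermediate
8 | lithium (4R,5R)-5-(tert-butyldimethylsilyloxy)-2,6,6-trimethyl-4-(pivaloyloxy)cyclohex-1-en-1-olate | [Li+].[O-]C1=C(C)C[C@@H](OC(=O)C(C)(C)C)[C@H](O[Si](C)(C)C(C)(C)C)C1(C)C | intermediate (not isolated)
9 | (4R,5R)-5-(tert-butyldimethylsilyloxy)-2,6,6-trimethyl-4-(pivaloyloxy)cyclohex-1-en-1-yl trifluoromethanesulfonate | CC1=C(OS(=O)(=O)C(F)(F)F)C(C)(C)[C@@H](O[Si](C)(C)C(C)(C)C)[C@H](OC(=O)C(C)(C)C)C1 | intermediate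
10 | methyl (4R,5R)-5-(tert-butyldimethylsilyloxy)-2,6,6-trimethyl-4-(pivaloyloxy)cyclohex-1-ene-1-carboxylate | CC1=C(C(=O)OC)C(C)(C)[C@@H](O[Si](C)(C)C(C)(C)C)[C@H](OC(=O)C(C)(C)C)C1 | intermediate
11 | [(4R,5R)-5-(tert-butyldimethylsilyloxy)-4-hydroxy-2,6,6-trimethylcyclohex-1-en-1-yl]methanol | CC1=C(CO)C(C)(C)[C@@H](O[Si](C)(C)C(C)(C)C)[C@H](O)C1 | intermediate
12 | {[(4R,5R)-5-(tert-butyldimethylsilyloxy)-4-hydroxy-2,6,6-trimethylcyclohex-1-en-1-yl]methyl}triphenylphosphonium bromide | CC1=C(C[P+](c2ccccc2)(c2ccccc2)c2ccccc2)C(C)(C)[C@@H](O[Si](C)(C)C(C)(C)C)[C@H](O)C1.[Br-] | intermediate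
13 | {[(4R,5R)-4,5-bis(tert-butyldimethylsilyloxy)-2,6,6-trimethylcyclohex-1-en-1-yl]methyl}triphenylphosphonium bromide | CC1=C(C[P+](c2ccccc2)(c2ccccc2)c2ccccc2)C(C)(C)[C@@H](O[Si](C)(C)C(C)(C)C)[C@H](O[Si](C)(C)C(C)(C)C)C1.[Br-] | intermediate
14 | crocetindialdehyde (all-E-8,8'-diapocarotene-8,8'-dial) | O=C/C(C)=C/C=C/C(C)=C/C=C/C=C(C)/C=C/C=C(C)/C=O | starting material
15 | ylide of 13, [(4R,5R)-4,5-bis(tert-butyldimethylsilyloxy)-2,6,6-trimethylcyclohex-1-en-1-yl]methylidene(triphenyl)phosphorane | CC1=C(C=P(c2ccccc2)(c2ccccc2)c2ccccc2)C(C)(C)[C@@H](O[Si](C)(C)C(C)(C)C)[C@H](O[Si](C)(C)C(C)(C)C)C1 | intermediate (not isolated)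
16 | (2R,3R)-2,3-bis(tert-butyldimethylsilyloxy)-8'-apo-β-caroten-8'-al (all-E) | CC1=C(/C=C/C(C)=C/C=C/C(C)=C/C=C/C=C(C)/C=C/C=C(C)/C=O)C(C)(C)[C@@H](O[Si](C)(C)C(C)(C)C)[C@H](O[Si](C)(C)C(C)(C)C)C1 | intermediate
17 | ylide of 12, [(4R,5R)-5-(tert-butyldimethylsilyloxy)-4-hydroxy-2,6,6-trimethylcyclohex-1-en-1-yl]methylidene(triphenyl)phosphorane | CC1=C(C=P(c2ccccc2)(c2ccccc2)c2ccccc2)C(C)(C)[C@@H](O[Si](C)(C)C(C)(C)C)[C@H](O)C1 | intermediate (not isolated)
18 | (2R,3R,2'R,3'R)-2,2',3'-tris(tert-butyldimethylsilyloxy)-β,β-caroten-3-ol (all-E) | CC1=C(/C=C/C(C)=C/C=C/C(C)=C/C=C/C=C(C)/C=C/C=C(C)/C=C/C2=C(C)C[C@@H](O)[C@H](O[Si](C)(C)C(C)(C)C)C2(C)C)C(C)(C)[C@@H](O[Si](C)(C)C(C)(C)C)[C@H](O[Si](C)(C)C(C)(C)C)C1 | intermediate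
19 | (2R,3R,2'R,3'R)-2,2',3'-tris(tert-butyldimethylsilyloxy)-β,β-caroten-3-yl hydrogen sulfate (all-E) | CC1=C(/C=C/C(C)=C/C=C/C(C)=C/C=C/C=C(C)/C=C/C=C(C)/C=C/C2=C(C)C[C@@H](OS(=O)(=O)O)[C@H](O[Si](C)(C)C(C)(C)C)C2(C)C)C(C)(C)[C@@H](O[Si](C)(C)C(C)(C)C)[C@H](O[Si](C)(C)C(C)(C)C)C1 | intermediate
20 | (2R,3R,2'R,3'R)-2,2',3'-trihydroxy-β,β-caroten-3-yl hydrogen sulfate (all-E) | CC1=C(/C=C/C(C)=C/C=C/C(C)=C/C=C/C=C(C)/C=C/C=C(C)/C=C/C2=C(C)C[C@@H](OS(=O)(=O)O)[C@H](O)C2(C)C)C(C)(C)[C@@H](O)[C@H](O)C1 | target

## Step count and least certain steps

Total: 13 steps. Longest linear sequence: 13 steps (1 → 4 → 5 → 6 → 7 → 9 → 10 → 11 → 12 → 13 → 16 → 18 → 19 → 20); compound 12 serves twice, as the precursor of 13 and as the partner in step 11.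

Step 2 (key step). The main risk is poor enantioface selection, because the conjugating group is an electron-poor vinyl ketone and not an arene, and the sense of induction is only inferred. Also possible are oxidation at the α,β-alkene, nucleophilic epoxidation by free hypochlorite, and Diels–Alder dimerisation or photolysis of 4 if turnover is slow. The fallback sets out from 4 and comes back at 5. Dimethyldioxirane in acetone at 0 °C, an electrophilic metal-free oxidant that should also choose the distal alkene, gives racemic cis-4,5-epoxy-2,6,6-trimethylcyclohex-2-en-1-one F1. Preparative chromatography on a cellulose tris(3,5-dimethylphenylcarbamate) phase then separates the enantiomers; the (4S,5R) enantiomer is 5 and the antipode is discarded.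

Step 1. O-Methylation may outrun C-methylation at an ortho carbon that already carries a methyl group, and the dienone may dimerise during the hot alkylation or the distillation. The fallback sets out from 1 and comes back at 4, building the dienone by dehydrogenation.
- Hydrogenation of 1 over Pd/C (H2, 5 bar, cyclohexane, 80 °C), stopped at the ketone, gives 2,6-dimethylcyclohexanone F2.
- LiN(i-Pr)2 in THF at −78 °C, then 2, gives 2,2,6-trimethylcyclohexanone F3.
- IBX in DMSO/fluorobenzene at 70 °C dehydrogenates toward the only enolisable side and gives 2,6,6-trimethylcyclohex-2-en-1-one F4.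
- Chloranil in refluxing tert-butanol, acting through the dienol, removes hydride from the ring methylene next to the quaternary carbon and gives 4.

Step 3. The carboxylate may attack too slowly at a secondary carbon, so that base-induced degradation of the enone oxide or of 6 (dienolisation toward a 1,4-dicarbonyl isomer) competes. The fallback sets out from 5 and comes back at 6. Specific-acid hydrolysis (catalytic HClO4, THF/H2O, 0 °C) opens the protonated oxide by anti attack of water at the allylic carbon and gives (4R,5R)-4,5-dihydroxy-2,6,6-trimethylcyclohex-2-en-1-one F5. Pivaloyl chloride and pyridine in CH2Cl2 at 0 °C then acylate the allylic hydroxyl in preference to the neopentyl one and return 6. Its weakness is that water attacking at C2 gives the enantiomeric diol, so regiochemical leakage lowers the enantiomeric purity; this is why it is only the fallback.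

Step 5. Hydride may add 1,2 to the carbonyl or attack the pivalate, and the doubly flanked enolate may be sulfonylated incompletely. The fallback sets out from 7 and comes back at 9, separating the two events. Copper hydride conjugate reduction ([(Ph3P)CuH]6 as catalyst, H2 under pressure, benzene/tert-butanol, rt) gives (3R,4R)-3-(tert-butyldimethylsilyloxy)-2,2,6-trimethyl-4-(pivaloyloxy)cyclohexanone F6 as a mixture of methyl epimers. KN(SiMe3)2 in THF at −78 °C can only enolise toward the methyl-bearing carbon, and N-(5-chloro-2-pyridyl)bis(trifluoromethanesulfonimide), a more reactive sulfonyl donor, gives 9.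

Step 10. Condensation may occur at both formyl groups despite the excess of 14, the hindered ylide may react sluggishly, and 7Z isomers may persist. The fallback sets out from 12 and 14 and comes back at 20, giving up the differentiation of the two ends.
- Double Wittig reaction of 14 with 2.4 equiv of 12 in 1,2-epoxybutane/EtOH at 65 °C gives symmetrical (2R,3R,2'R,3'R)-2,2'-bis(tert-butyldimethylsilyloxy)-β,β-carotene-3,3'-diol F7.
- One equivalent of SO3·pyridine sulfates one of the two equivalent C3 hydroxyls and gives (2R,3R,2'R,3'R)-2,2'-bis(tert-butyldimethylsilyloxy)-3'-hydroxy-β,β-caroten-3-yl hydrogen sulfate F8. Neutral F7 is recovered and the mono- and bis-sulfated species are separated by their charge.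
- Bu4NF/AcOH as in step 13 gives 20.

Site selection between O2 and O3 stays secured by protection; only the mono/bis distribution becomes statistical.

## Further compounds

F1 | step 2 | racemic cis-4,5-epoxy-2,6,6-trimethylcyclohex-2-en-1-one | O=C1C(C)=CC2OC2C1(C)C
F2 | step 1 | 2,6-dimethylcyclohexanone (cis/trans mixture) | CC1CCCC(C)C1=O
F3 | step 1 | 2,2,6-trimethylcyclohexanone (racemic) | CC1CCCC(C)(C)C1=O
F4 | step 1 | 2,6,6-trimethylcyclohex-2-en-1-one | CC1=CCCC(C)(C)C1=O
F5 | step 3 | (4R,5R)-4,5-dihydroxy-2,6,6-trimethylcyclohex-2-en-1-one | O=C1C(C)=C[C@@H](O)[C@H](O)C1(C)C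
F6 | step 5 | (3R,4R)-3-(tert-butyldimethylsilyloxy)-2,2,6-trimethyl-4-(pivaloyloxy)cyclohexanone (C6 epimers) | O=C1C(C)C[C@@H](OC(=O)C(C)(C)C)[C@H](O[Si](C)(C)C(C)(C)C)C1(C)C
F7 | step 10 | (2R,3R,2'R,3'R)-2,2'-bis(tert-butyldimethylsilyloxy)-β,β-carotene-3,3'-diol (all-E) | CC1=C(/C=C/C(C)=C/C=C/C(C)=C/C=C/C=C(C)/C=C/C=C(C)/C=C/C2=C(C)C[C@@H](O)[C@H](O[Si](C)(C)C(C)(C)C)C2(C)C)C(C)(C)[C@@H](O[Si](C)(C)C(C)(C)C)[C@H](O)C1
F8 | step 10 | (2R,3R,2'R,3'R)-2,2'-bis(tert-butyldimethylsilyloxy)-3'-hydroxy-β,β-caroten-3-yl hydrogen sulfate (all-E) | CC1=C(/C=C/C(C)=C/C=C/C(C)=C/C=C/C=C(C)/C=C/C=C(C)/C=C/C2=C(C)C[C@@H](OS(=O)(=O)O)[C@H](O[Si](C)(C)C(C)(C)C)C2(C)C)C(C)(C)[C@@H](O[Si](C)(C)C(C)(C)C)[C@H](O)C1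
A1 | alternative 1 | C40 acetylenic 14,14'-diol tetrakis-TBS ether (epimers at C14 and C14') | CC1=C(C/C=C(C)/C=C/C=C(C)/C(O)C#CC(O)/C(C)=C/C=C/C(C)=C/CC2=C(C)C[C@@H](O[Si](C)(C)C(C)(C)C)[C@H](O[Si](C)(C)C(C)(C)C)C2(C)C)C(C)(C)[C@@H](O[Si](C)(C)C(C)(C)C)[C@H](O[Si](C)(C)C(C)(C)C)C1
A2 | alternative 1 | bis-silylated retro-C19 trienal | CC1=C(C/C=C(C)/C=C/C=C(C)/C=O)C(C)(C)[C@@H](O[Si](C)(C)C(C)(C)C)[C@H](O[Si](C)(C)C(C)(C)C)C1
A3 | alternative 1 | ethyne-1,2-diylbis(magnesium bromide) | Br[Mg]C#C[Mg]Br
A4 | alternative 2 | (3R,4R)-3-(tert-butyldimethylsilyloxy)-4-hydroxy-2,2,6-trimethylcyclohexanone (C6 methyl epimers) | CC1C(=O)C(C)(C)[C@@H](O[Si](C)(C)C(C)(C)C)[C@H](O)C1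
A5 | alternative 2 | (2R)-2-(tert-butyldimethylsilyloxy)-3,3,5-trimethyl-4-oxohex-5-enal | C=C(C)C(=O)C(C)(C)[C@@H](O[Si](C)(C)C(C)(C)C)C=O
A6 | alternative 2 | (R)-pantolactone | CC1(C)COC(=O)[C@@H]1O
A7 | alternative 3 | (2R,3R)-2-hydroxy-3-(tert-butyldimethylsilyloxy)-β-cyclogeranyl phenyl sulfone | CC1=C(CS(=O)(=O)c2ccccc2)C(C)(C)[C@@H](O)[C@H](O[Si](C)(C)C(C)(C)C)C1
A8 | alternative 3 | threo (E)-5-(tert-butyldimethylsilyloxy)-6,7-epoxy-3,7-dimethyloct-2-enyl phenyl sulfone | CC1(C)O[C@H]1[C@H](O[Si](C)(C)C(C)(C)C)C/C(C)=C/CS(=O)(=O)c1ccccc1
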